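## Structural features

The target consists of two bicycles joined by a single methylene group: a 6-methoxy-2,8-dimethyl-2H-chromene (benzene ring A fused to pyran ring B, with a styrenic C3=C4 bond) and a trans-fused 1,2,3,3a,7,7a-hexahydro-4H-inden-4-one (cyclohexenone ring C fused to cyclopentane ring D), the methylene running from chromene C2 to C6 of ring C. Ring C is a fully substituted enone (C4=O, C5=C6) whose α-carbon C5 bears a 2-hydroxy-2-methylpropyl chain, and rings C and D share C3a and C7a, two directly bonded quaternary carbons that each carry a methyl group, trans to one another, in the (3aS,7aR) configuration. The third stereocentre, chromene C2 (R), is a quaternary ether carbon (O1, C3, CH3, CH2) separated from C7a by the linking CH2, C6 and C7, so neither stereochemical unit can be relied on to control the other. The fragile parts are the electron-rich chromene (an allylic aryl ether that opens or dimerises in strong acid), the linking CH2 (the γ-position of the enone, so strong base could expel the phenoxide by vinylogous β-elimination) and the tertiary alcohol (dehydration, or lactol formation on the C4 carbonyl). The real difficulty is the pair C3a/C7a: two adjacent all-carbon quaternary centres, trans on a trans-hydrindane, in one absolute sense, with only the C4 carbonyl nearby as a handle; the hindered ether carbon C2 comes second. The key step uses the fact that C3a is the α-carbon of the C4 ketone, that C7a is the β-carbon of an enone whose carbonyl carbon is C6 (reached through C7), and that C5=C6 is the enone bond of an aldol condensation between the C5 methylene and that carbonyl; cutting C3a–C7a and C5=C6 unfolds rings C and D into a linear, terpenoid-like diketo-enone.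

## Logic of the disconnections

**29 ⇒ 28 ⇒ 27 ⇒ 26.** No skeletal bond is cut. The tertiary O–H is traced to an O–Si bond (28), and the C3=C4 bond of ring B to a C4 carbinol (27) and then a C4 carbonyl (26). The reason is that a C4 carbonyl makes C2 of ring B the β-carbon of a pyranone, an electrophilic site. The gain is that the acid-sensitive alkene appears only two steps from the end. The demand is a hydride reduction that touches the ring B carbonyl but not the ring C enone, and a mild dehydration.

**26 ⇒ 23 + 17.** The bond between C2 of ring B and the methylene on C6 of ring C is cut. It is the only bond that divides the molecule into two bicycles of similar size, and both ends have natural polarity: C2 is the 2-position of a benzopyrylium ion (24), and the methylene is the γ-terminus of a dienol ether. The gain is convergence: 23 has no stereocentre and 17 carries only C3a/C7a. The demand is that the forward step creates the quaternary C2 in the R sense by reagent control, and only at the γ-terminus.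

**17 ⇒ 16.** The dienol ether O–Si bond is traced to the enone. The demand is deprotonation at the C6 methyl group and not at C7.

**16 ⇒ 14 (key).** C5=C6 (aldol condensation) and C3a–C7a (Michael addition) are cut. Two rings and both quaternary stereocentres disappear, leaving an acyclic chain with one E-alkene and one epimerisable, irrelevant centre. The demand is a cascade that forms C3a–C7a first, trans and in one absolute sense, then closes ring C at the correct carbonyl.

**14 ⇒ 13 ⇒ 10.** Both carbonyls of 14 are traced to carbinols (13). This is the improvement in how the precursor is released: 14 appears in one buffered oxidation, never meets acid or base before the cascade, and no ketone (or ketal, which Me3Al would open) is present when organoaluminium reagents are used. Then the alkenyl–carbinol bond C2–C3 and the C4–CH3 bond are cut together, because an E-trisubstituted alkene is the product of syn methyl-metalation of the terminal alkyne of 10. The demand is regio- and syn-selective carbometalation and transfer to the aldehyde with retention.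

**10 ⇒ 9 ⇒ 7 + 3.** The carbinol is traced to ketone 9, and the bond between the carbonyl carbon and the side-chain CH2 is cut (acyl substitution of 7 by 8, made from 3). The gain is two small pieces. The demand is single addition in the presence of the alkyne C–H.

**7 ⇒ 5 ⇒ 4.** The amide C–N bond and then the α-C–CH3 bond are cut, back to commercial 4. The demand is methylation at the α-carbon only.

**3 ⇒ 2 ⇒ 1.** The O–Si bond and the two C–CH3 bonds of the tertiary carbinol are cut, back to ester 1. The silyl ether is kept throughout because a free γ-hydroxy ketone would close to a lactol and block enolisation.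

**23 ⇒ 21 ⇒ 18.** Ring B of 23 is opened at O1–C2 and the C2–C3 bond is cut (Claisen condensation with ethyl acetate, through 22). The aryl–acyl bond of 21 is cut (Fries rearrangement) back to phenol 18. The demand is acylation at the one free ortho position.

## Other disconnections considered

**Alternative 1:** The cut removes three bonds of ring A (C4a–C8a, C5–C6, C7–C8). Because C4a–C8a also closes ring B, both rings open and the chromene becomes the tethered diyne A2 (a propynyl ether on the tertiary oxygen and a Z-enyne, with C2 already in place) plus methoxyethyne A3. The forward key step is a metal-templated [2+2+2] cyclotrimerisation (CpCo(CO)2 or RhCl(PPh3)3): the two alkynes of A2 would form a metallacyclopentadiene that takes up A3 and gives the silyl-protected hydroxymethyl chromene A1.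
- In its favour: rings A and B and the full arene substitution pattern would arise in one operation, and the C3=C4 bond is carried in as the Z-alkene of A2, so no chromanone has to be reduced and dehydrated. C2 is fixed beforehand in a small tertiary carbinol whose configuration can be secured by established asymmetric chemistry. On this last point the alternative is the better plan, because step 13 of the chosen route depends on an untested catalyst-controlled addition.
- Against it here: nothing in A2 dictates whether A3 inserts with its methoxy group at C6 or C7, and A3 is volatile and prone to polymerise. A hindered tertiary ynol ether next to a Z-enyne would need about seven steps, whereas 23 takes two from 18; the key step would build ring A, which the chosen plan buys. A1 would then have to be joined to ring C through a neopentyl-type CH2–O carbon on a quaternary ether centre, a poor electrophile, so a different coupling and a different bicyclic partner would be needed.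
- Comparison: on structure it addresses the easier half and leaves C3a/C7a untouched, so the two plans are equal in still needing 16 or a relative. On mechanism it trades an enantiofacial risk for a regiochemical one. On step economy it is longer by roughly six to eight steps.

**Alternative 2:** The cut removes the ring D bonds C3a–C3 and C7a–C1, leaving C3a–C7a as the central bond of a succinate. In the forward key step the bis-enolate of di-(−)-menthyl 2,3-dimethylsuccinate A5 (two equivalents of a lithium amide) is alkylated at both carbons by 1,3-dibromopropane A6 to give the C2-symmetric trans-diester A4.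
- In its favour: both quaternary centres are made in one flask by plain enolate alkylation, and the trans relation follows from the symmetry of the bis-enolate. The absolute sense comes from a cheap stoichiometric auxiliary available in both enantiomeric forms, and diastereomers of A4 could be removed by crystallisation. In security of stereocontrol at C3a/C7a this alternative is the better plan, since step 9 relies on catalyst control of an unusually crowded Michael addition.
- Against it here: each enolate carbon of A5 is already fully substituted, so the ring-closing second alkylation must make a quaternary carbon next to a quaternary carbon by SN2, where elimination and O-alkylation compete. Auxiliary control shown on unsubstituted succinates need not carry over. The two identical, neopentyl-type esters of A4 must then be differentiated and homologated separately (one into the C4 acyl group with C5 and its side chain, the other by one carbon into C7 with the C6 carbonyl) before ring C can be closed, about ten steps on hindered centres to reach 16.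
- Comparison: on structure it attacks exactly the hardest element. On mechanism it replaces a reversible conjugate addition by an irreversible double alkylation. On step economy the chosen plan, which forms rings C and D and both centres in one step from a chain made in eight, is about twice as short; from 16 onwards the two plans are equal.

**Alternative 3:** The cut is the O1–C2 bond of ring B. The whole carbon skeleton is first assembled as the E-trisubstituted alkene A9 (an ortho-allylated phenol) and a Shi epoxidation gives epoxide A8. In the key step the phenol oxygen opens A8 at its tertiary carbon in a 6-endo closure with inversion to give the 3-hydroxychroman A7; the C3 hydroxyl is then eliminated towards C4.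
- In its favour: C2 is set by two stereospecific, well-understood events (a dioxirane epoxidation with predictable facial sense on E-trisubstituted alkenes, and an invertive opening favoured at the more substituted carbon). In reliability of stereocontrol at C2 this alternative is the better plan. The later elimination can only go towards C4, because C2 has no hydrogen.
- Against it here: the 4-methoxyphenol of A9 is a hydroquinone monoether that the dioxirane (or KHSO5) would oxidise to a quinone, so the phenol must be protected for the epoxidation and freed for the closure. Acid activation of a tertiary epoxide risks partial ionisation and erosion at C2, as well as 5-exo competition. Eliminating a secondary alcohol next to a quaternary ether carbon needs a syn-elimination (selenoxide or xanthate) to avoid ring contraction. A9 itself requires γ-alkylation of the dienolate of 16 with an allylic halide, a less selective process than addition to a cation in step 13.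
- Comparison: on structure both plans complete ring B late and are equal in leaving the C3a/C7a problem to another step. On mechanism the alternative is stereospecific where the chosen plan is catalyst-controlled. On step economy ring B costs about five steps after fragment union (protection, epoxidation, deprotection and closure, elimination) against three (addition, reduction, dehydration), and the union is less convergent.

Key step: step 9

Remark on the chemistry: the target is read as (2R) at the chromene carbon and (3aS,7aR) in the hydrindenone with trans angular methyl groups; the atom mapping of 14 onto 16 and of 16 onto 29 was checked and needs no correction; the sense of induction of each chiral catalyst is assumed to be adjustable by taking its enantiomer or pseudo-enantiomer.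

## Steps

Step 1
Reactants: 1 ethyl 3-bromopropanoate
Product: 2 4-bromo-2-methylbutan-2-ol
Conditions: MeMgBr (2.2 equiv), Et2O, 0 °C → rt; aq. NH4Cl
Reagents that add atoms: methylmagnesium bromide, C[Mg]Br
Why: Double Grignard addition to an ester; the intermediate ketone is more electrophilic than the ester, so the tertiary alcohol results. The primary bromide is not displaced by a Grignard reagent at 0 °C without a copper salt.

Step 2
Reactants: 2 4-bromo-2-methylbutan-2-ol
Product: 3 (4-bromo-2-methylbutan-2-yl)oxytriethylsilane
Conditions: TESOTf, 2,6-lutidine, CH2Cl2, 0 °C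
Reagents that add atoms: triethylsilyl trifluoromethanesulfonate, CC[Si](CC)(CC)OS(=O)(=O)C(F)(F)F
Why: Silyl triflate with a hindered pyridine base is the standard silylation of a tertiary alcohol. The ether removes the proton that would quench the Grignard reagent and later prevents lactol formation on the ketone.

Step 3
Reactants: 4 hept-6-ynoic acid
Product: 5 (±)-2-methylhept-6-ynoic acid
Conditions: LiN(i-Pr)2 (3.1 equiv), THF, −78 → 0 °C; MeI (1.05 equiv), −78 → 0 °C; aq. HCl
Reagents that add atoms: iodomethane, CI
Why: Alkylation of a carboxylic acid enediolate; the third equivalent of base covers the alkyne C–H, and the enediolate carbon is far more nucleophilic towards MeI than a lithium acetylide in THF without a polar additive. The new centre is racemic, which is harmless because it is erased by enolisation in step 9.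

Step 4
Reactants: 5 (±)-2-methylhept-6-ynoic acid
Product: 7 (±)-N-methoxy-N,2-dimethylhept-6-ynamide, via acyl imidazolide 6 (not isolated)
Conditions: CDI, CH2Cl2, rt; then MeNH(OMe)·HCl, rt
Reagents that add atoms: N,O-dimethylhydroxylamine hydrochloride, CNOC.Cl
Why: Acyl imidazolide activation followed by aminolysis (Weinreb amide formation) under near-neutral conditions that leave the terminal alkyne untouched.

Step 5
Reactants: 3 (4-bromo-2-methylbutan-2-yl)oxytriethylsilane (2.2 equiv) and 7 (±)-N-methoxy-N,2-dimethylhept-6-ynamide
Product: 9 (±)-2,6-dimethyl-2-(triethylsilyloxy)undec-10-yn-5-one, via Grignard reagent 8 (not isolated)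
Conditions: Mg, THF, 40 °C; then 7, 0 °C; aq. NH4Cl
Reagents that add atoms: none
Why: Weinreb ketone synthesis; the chelated tetrahedral magnesium adduct prevents a second addition. The excess of 8 covers any deprotonation of the terminal alkyne, which is reprotonated on work-up.

Step 6
Reactants: 9 (±)-2,6-dimethyl-2-(triethylsilyloxy)undec-10-yn-5-one
Product: 10 2,6-dimethyl-2-(triethylsilyloxy)undec-10-yn-5-ol (mixture of diastereomers)
Conditions: NaBH4, MeOH, 0 °C
Reagents that add atoms: none
Why: Borohydride reduction parks the ketone as a secondary alcohol, which Me3Al only deprotonates, whereas it would methylate a ketone or open a ketal. The carbinol centre is formed unselectively and is erased by the oxidation in step 8.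

Step 7
Reactants: 10 2,6-dimethyl-2-(triethylsilyloxy)undec-10-yn-5-ol
Product: 13 (3E)-4,8,12-trimethyl-12-(triethylsilyloxy)tridec-3-ene-2,9-diol (mixture of diastereomers), via alkenylalane 11 (not isolated), via lithium alanate 12 (not isolated)
Conditions: Me3Al (3.5 equiv), Cp2ZrCl2 (0.3 equiv), CH2Cl2, 0 °C → rt; volatiles removed; n-BuLi, hexane–THF, −78 °C; MeCHO, −78 → 0 °C; aq. potassium sodium tartrate
Reagents that add atoms: trimethylaluminium, C[Al](C)C; acetaldehyde, CC=O
Why: Zirconium-catalysed methylalumination (Negishi carboalumination) adds CH3 and Al syn across the terminal alkyne with Al on the terminal carbon, which fixes the E geometry. The derived lithium alkenylalanate transfers the alkenyl group to acetaldehyde with retention, while the hydroxyl travels as its aluminium alkoxide. The new carbinol centre is unselective and irrelevant.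

Step 8
Reactants: 13 (3E)-4,8,12-trimethyl-12-(triethylsilyloxy)tridec-3-ene-2,9-diol
Product: 14 (3E)-4,8,12-trimethyl-12-(triethylsilyloxy)tridec-3-ene-2,9-dione (racemic at C8)
Conditions: Dess–Martin periodinane, NaHCO3, CH2Cl2, 0 °C → rt
Reagents that add atoms: none
Why: Dess–Martin oxidation converts the allylic and the saturated secondary alcohol into ketones in one buffered, near-neutral operation. The tertiary silyl ether is kept and the E-enone is not isomerised.

Step 9
Reactants: 14 (3E)-4,8,12-trimethyl-12-(triethylsilyloxy)tridec-3-ene-2,9-dione
Product: 16 (3aS,7aR)-3a,6,7a-trimethyl-5-[2-methyl-2-(triethylsilyloxy)propyl]-1,2,3,3a,7,7a-hexahydro-4H-inden-4-one, via Michael adduct 15 (not isolated)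
Conditions: 9-amino-9-deoxy-epi-quinine (20 mol %), PhCO2H (40 mol %), toluene, 50 °C; then KOH, MeOH, 0 °C → rt
Reagents that add atoms: none
Why: The primary amine condenses with the unhindered methyl ketone of 14 to give an E-iminium ion, and the more substituted enol of the internal ketone, held close by hydrogen bonding to the protonated quinuclidine–benzoate, adds through C8 to the β-carbon C4; hydrolysis releases diketone 15, whose C10 methylene enolate (KOH) adds to the methyl ketone and loses water by an E1cB step. The closest known reaction types are the primary-amine-catalysed intramolecular Michael addition of ketones to enones and the Robinson-type Michael–aldol annulation. Ring D closes in a 5-exo-trig mode (the C10 enol could reach C4 only through a seven-membered transition state), and ring C closes by a 6-(enolexo)-exo-trig aldol addition. C7a is set by the face of the E-iminium ion that the cinchona scaffold leaves open, which is why the E geometry fixed in step 7 matters. C3a is set relative to C7a in the ring-forming transition state: the acyl arm on C8 and the acylmethyl arm on C4 take opposite faces of the forming cyclopentane, which puts the two methyl groups trans, and because the Michael step is reversible at 50 °C the less crowded trans adduct should also be the one that accumulates. Three selectivities are needed: Michael before aldol (no six-membered aldol exists until ring D is formed); attack of C10 on the methyl ketone and not of the methyl ketone CH3 on the carbonyl next to quaternary C3a (sterics, and only the former gives the fully substituted enone); and aldol condensation faster than retro-Michael (fast hydroxide-mediated closure at 0 °C). The pseudo-enantiomeric amine from quinidine is taken if a first run shows the opposite sense at C7a.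

Step 10
Reactants: 16 (3aS,7aR)-3a,6,7a-trimethyl-5-[2-methyl-2-(triethylsilyloxy)propyl]-1,2,3,3a,7,7a-hexahydro-4H-inden-4-one
Product: 17 (3aS,7aR)-4-(tert-butyldimethylsilyloxy)-3a,7a-dimethyl-6-methylidene-5-[2-methyl-2-(triethylsilyloxy)propyl]-2,3,3a,6,7,7a-hexahydro-1H-indene
Conditions: LiN(i-Pr)2, THF–DMPU, −78 °C; TBSCl, −78 → 0 °C
Reagents that add atoms: tert-butyldimethylsilyl chloride, CC(C)(C)[Si](C)(C)Cl
Why: Kinetic γ-deprotonation of an enone that has no α'-hydrogen, then O-silylation of the extended enolate (silyl dienol ether formation). The exocyclic methyl is freely accessible, whereas the only stereoelectronically suitable (axial) hydrogen on C7 is neopentylic and 1,3-diaxial to the C3a methyl group, so the exocyclic methylene isomer should dominate. C3a and C7a are quaternary and cannot epimerise.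

Step 11
Reactants: 18 4-methoxy-2-methylphenol
Product: 21 1-(2-hydroxy-5-methoxy-3-methylphenyl)ethan-1-one, via aryl acetate 19 (not isolated), via difluoroboron chelate 20 (not isolated)
Conditions: Ac2O, BF3·OEt2, 90 °C; aq. NaOAc, 60 °C
Reagents that add atoms: acetic anhydride, CC(=O)OC(C)=O
Why: O-acetylation followed by Lewis-acid Fries rearrangement. The para position is blocked by OMe and one ortho position by CH3, so the acetyl group can only reach the remaining ortho carbon, where it is held as the boron chelate that the acetate work-up cleaves.

Step 12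
Reactants: 21 1-(2-hydroxy-5-methoxy-3-methylphenyl)ethan-1-one
Product: 23 6-methoxy-2,8-dimethyl-4H-chromen-4-one, via 1,3-diketone 22 (not isolated)
Conditions: NaH, EtOAc, THF, reflux; then conc. HCl, MeOH, 60 °C
Reagents that add atoms: ethyl acetate, CCOC(C)=O
Why: Claisen condensation of the phenoxide–enolate with ethyl acetate gives the 1,3-diketone. Acid then closes the pyranone by addition of the phenol to the enolised diketone and loss of water, the classical 2-methylchromone synthesis.

Step 13
Reactants: 23 6-methoxy-2,8-dimethyl-4H-chromen-4-one (1.5 equiv) and 17 (3aS,7aR)-4-(tert-butyldimethylsilyloxy)-3a,7a-dimethyl-6-methylidene-5-[2-methyl-2-(triethylsilyloxy)propyl]-2,3,3a,6,7,7a-hexahydro-1H-indene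
Product: 26 (3aS,7aR)-6-{[(2R)-6-methoxy-2,8-dimethyl-4-oxo-3,4-dihydro-2H-chromen-2-yl]methyl}-3a,7a-dimethyl-5-[2-methyl-2-(triethylsilyloxy)propyl]-1,2,3,3a,7,7a-hexahydro-4H-inden-4-one, via benzopyrylium triflate 24 (not isolated), via silyl enol ether 25 (not isolated)
Conditions: TBSOTf, toluene, 60 °C; then 17, the appropriate enantiomer of 3,5-dihydro-4H-dinaphtho[2,1-c:1',2'-e]silepine-4,4-diol (20 mol %), −78 °C; 1 M HCl, THF, 0 °C
Reagents that add atoms: none
Why: Proposed new method: a vinylogous Mukaiyama addition to a 2-methyl-4-silyloxybenzopyrylium ion under anion-binding catalysis; TBSOTf turns 23 into the pyrylium triflate 24, the silanediol holds the triflate by two hydrogen bonds so that a chiral anion shields one face of C2, and the unhindered exocyclic CH2 of 17 (its α-carbon C5 is fully substituted, so only the γ-terminus can bond) adds to C2, the silyl group of 17 passing to triflate and the enol ether 25 being hydrolysed to 26. C2 is thereby set as (R) by the catalyst, whose enantiomer is chosen after a first run, while the distant (3aS,7aR) centres can at most cause a matched or mismatched pairing. The closest known reaction types are the silanediol- or thiourea-catalysed enantioselective addition of silyl ketene acetals to 4-silyloxybenzopyrylium triflates that lack a 2-substituent and the non-asymmetric vinylogous addition of silyloxy dienes to 2-substituted benzopyrylium salts, which together show the activation mode, the γ-selectivity and the formation of a fully substituted C2, but not their combination.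

Step 14
Reactants: 26 (3aS,7aR)-6-{[(2R)-6-methoxy-2,8-dimethyl-4-oxo-3,4-dihydro-2H-chromen-2-yl]methyl}-3a,7a-dimethyl-5-[2-methyl-2-(triethylsilyloxy)propyl]-1,2,3,3a,7,7a-hexahydro-4H-inden-4-one
Product: 27 (3aS,7aR)-6-{[(2R)-4-hydroxy-6-methoxy-2,8-dimethyl-3,4-dihydro-2H-chromen-2-yl]methyl}-3a,7a-dimethyl-5-[2-methyl-2-(triethylsilyloxy)propyl]-1,2,3,3a,7,7a-hexahydro-4H-inden-4-one (both C4 epimers of the chromanol)
Conditions: NaBH4, MeOH–CH2Cl2, −40 → 0 °C
Reagents that add atoms: none
Why: Chemoselective borohydride reduction: the aryl ketone of the chromanone, flanked by a CH2 group, should be reduced at low temperature faster than the fully substituted enone whose carbonyl sits next to quaternary C3a (ketone-over-enone selectivity of NaBH4 in the absence of cerium salts). The C4 carbinol is formed as a mixture and is removed in step 15.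

Step 15
Reactants: 27 (3aS,7aR)-6-{[(2R)-4-hydroxy-6-methoxy-2,8-dimethyl-3,4-dihydro-2H-chromen-2-yl]methyl}-3a,7a-dimethyl-5-[2-methyl-2-(triethylsilyloxy)propyl]-1,2,3,3a,7,7a-hexahydro-4H-inden-4-one
Product: 28 (3aS,7aR)-6-{[(2R)-6-methoxy-2,8-dimethyl-2H-chromen-2-yl]methyl}-3a,7a-dimethyl-5-[2-methyl-2-(triethylsilyloxy)propyl]-1,2,3,3a,7,7a-hexahydro-4H-inden-4-one
Conditions: TsOH·H2O (5 mol %), 4 Å MS, toluene, 50 °C
Reagents that add atoms: none
Why: Acid-catalysed E1 dehydration of a 4-chromanol through the benzylic cation stabilised by the ring oxygen; the only β-hydrogens are on C3, so the styrenic C3=C4 bond is the sole outcome. C2 is not involved, and the silyl-protected tertiary alcohol cannot ionise under these mild, dry conditions.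

Step 16
Reactants: 28 (3aS,7aR)-6-{[(2R)-6-methoxy-2,8-dimethyl-2H-chromen-2-yl]methyl}-3a,7a-dimethyl-5-[2-methyl-2-(triethylsilyloxy)propyl]-1,2,3,3a,7,7a-hexahydro-4H-inden-4-one
Product: 29 (3aS,7aR)-5-(2-hydroxy-2-methylpropyl)-6-{[(2R)-6-methoxy-2,8-dimethyl-2H-chromen-2-yl]methyl}-3a,7a-dimethyl-1,2,3,3a,7,7a-hexahydro-4H-inden-4-one (CNP0295366.2)
Conditions: TBAF, AcOH, THF, 0 °C → rt
Reagents that add atoms: none
Why: Fluoride cleavage of the triethylsilyl ether; buffering with acetic acid keeps the medium too weakly basic for γ-deprotonation of the enone, and no acid strong enough to harm the chromene is present. All three stereocentres are quaternary and untouched.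

## Compound list

1 | ethyl 3-bromopropanoate | CCOC(=O)CCBr | starting material
2 | 4-bromo-2-methylbutan-2-ol | CC(C)(O)CCBr | intermediate
3 | (4-bromo-2-methylbutan-2-yl)oxytriethylsilane | CC[Si](CC)(CC)OC(C)(C)CCBr | intermediate
4 | hept-6-ynoic acid | C#CCCCCC(=O)O | starting material
5 | (±)-2-methylhept-6-ynoic acid | C#CCCCC(C)C(=O)O | intermediate
6 | 1-(2-methylhept-6-ynoyl)-1H-imidazole | C#CCCCC(C)C(=O)n1ccnc1 | intermediate (not isolated)
7 | (±)-N-methoxy-N,2-dimethylhept-6-ynamide | C#CCCCC(C)C(=O)N(C)OC | intermediate
8 | [3-methyl-3-(triethylsilyloxy)butyl]magnesium bromide | CC[Si](CC)(CC)OC(C)(C)CC[Mg]Br | intermediate (not isolated)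
9 | (±)-2,6-dimethyl-2-(triethylsilyloxy)undec-10-yn-5-one | C#CCCCC(C)C(=O)CCC(C)(C)O[Si](CC)(CC)CC | intermediate
10 | 2,6-dimethyl-2-(triethylsilyloxy)undec-10-yn-5-ol (diastereomer mixture) | C#CCCCC(C)C(O)CCC(C)(C)O[Si](CC)(CC)CC | intermediate
11 | [(1E)-7-(dimethylalumanyloxy)-2,6,10-trimethyl-10-(triethylsilyloxy)undec-1-en-1-yl]dimethylalumane | C[Al](C)/C=C(\C)CCCC(C)C(O[Al](C)C)CCC(C)(C)O[Si](CC)(CC)CC | intermediate (not isolated)
12 | lithium butyl[(1E)-7-(dimethylalumanyloxy)-2,6,10-trimethyl-10-(triethylsilyloxy)undec-1-en-1-yl]dimethylaluminate | [Li+].CCCC[Al-](C)(C)/C=C(\C)CCCC(C)C(O[Al](C)C)CCC(C)(C)O[Si](CC)(CC)CC | intermediate (not isolated)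
13 | (3E)-4,8,12-trimethyl-12-(triethylsilyloxy)tridec-3-ene-2,9-diol (diastereomer mixture) | CC(O)/C=C(\C)CCCC(C)C(O)CCC(C)(C)O[Si](CC)(CC)CC | intermediate
14 | (3E)-4,8,12-trimethyl-12-(triethylsilyloxy)tridec-3-ene-2,9-dione (racemic at C8) | CC(=O)/C=C(\C)CCCC(C)C(=O)CCC(C)(C)O[Si](CC)(CC)CC | intermediate
15 | 1-[(1S,2R)-1,2-dimethyl-2-(2-oxopropyl)cyclopentyl]-4-methyl-4-(triethylsilyloxy)pentan-1-one | O=C(CCC(C)(C)O[Si](CC)(CC)CC)[C@@]1(C)CCC[C@]1(C)CC(C)=O | intermediate (not isolated)
16 | (3aS,7aR)-3a,6,7a-trimethyl-5-[2-methyl-2-(triethylsilyloxy)propyl]-1,2,3,3a,7,7a-hexahydro-4H-inden-4-one | CC1=C(CC(C)(C)O[Si](CC)(CC)CC)C(=O)[C@@]2(C)CCC[C@]2(C)C1 | intermediate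
17 | (3aS,7aR)-4-(tert-butyldimethylsilyloxy)-3a,7a-dimethyl-6-methylidene-5-[2-methyl-2-(triethylsilyloxy)propyl]-2,3,3a,6,7,7a-hexahydro-1H-indene | C=C1C(CC(C)(C)O[Si](CC)(CC)CC)=C(O[Si](C)(C)C(C)(C)C)[C@@]2(C)CCC[C@]2(C)C1 | intermediate
18 | 4-methoxy-2-methylphenol | COc1ccc(O)c(C)c1 | starting material
19 | 4-methoxy-2-methylphenyl acetate | COc1ccc(OC(C)=O)c(C)c1 | intermediate (not isolated)
20 | O,O-difluoroboron chelate of 1-(2-hydroxy-5-methoxy-3-methylphenyl)ethanone | COc1cc(C)c2O[B-](F)(F)[O+]=C(C)c2c1 | intermediate (not isolated)
21 | 1-(2-hydroxy-5-methoxy-3-methylphenyl)ethan-1-one | COc1cc(C)c(O)c(C(C)=O)c1 | intermediate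
22 | 1-(2-hydroxy-5-methoxy-3-methylphenyl)butane-1,3-dione | COc1cc(C)c(O)c(C(=O)CC(C)=O)c1 | intermediate (not isolated)
23 | 6-methoxy-2,8-dimethyl-4H-chromen-4-one | COc1cc(C)c2oc(C)cc(=O)c2c1 | intermediate
24 | 4-(tert-butyldimethylsilyloxy)-6-methoxy-2,8-dimethylchromenylium trifluoromethanesulfonate | COc1cc(C)c2[o+]c(C)cc(O[Si](C)(C)C(C)(C)C)c2c1.[O-]S(=O)(=O)C(F)(F)F | intermediate (not isolated)
25 | (3aS,7aR)-6-{[(2R)-4-(tert-butyldimethylsilyloxy)-6-methoxy-2,8-dimethyl-2H-chromen-2-yl]methyl}-3a,7a-dimethyl-5-[2-methyl-2-(triethylsilyloxy)propyl]-1,2,3,3a,7,7a-hexahydro-4H-inden-4-one | COc1cc(C)c2c(c1)C(O[Si](C)(C)C(C)(C)C)=C[C@@](C)(CC1=C(CC(C)(C)O[Si](CC)(CC)CC)C(=O)[C@@]3(C)CCC[C@]3(C)C1)O2 | intermediate (not isolated)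
26 | (3aS,7aR)-6-{[(2R)-6-methoxy-2,8-dimethyl-4-oxo-3,4-dihydro-2H-chromen-2-yl]methyl}-3a,7a-dimethyl-5-[2-methyl-2-(triethylsilyloxy)propyl]-1,2,3,3a,7,7a-hexahydro-4H-inden-4-one | COc1cc(C)c2c(c1)C(=O)C[C@@](C)(CC1=C(CC(C)(C)O[Si](CC)(CC)CC)C(=O)[C@@]3(C)CCC[C@]3(C)C1)O2 | intermediate
27 | (3aS,7aR)-6-{[(2R)-4-hydroxy-6-methoxy-2,8-dimethyl-3,4-dihydro-2H-chromen-2-yl]methyl}-3a,7a-dimethyl-5-[2-methyl-2-(triethylsilyloxy)propyl]-1,2,3,3a,7,7a-hexahydro-4H-inden-4-one (C4 epimers) | COc1cc(C)c2c(c1)C(O)C[C@@](C)(CC1=C(CC(C)(C)O[Si](CC)(CC)CC)C(=O)[C@@]3(C)CCC[C@]3(C)C1)O2 | intermediate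
28 | (3aS,7aR)-6-{[(2R)-6-methoxy-2,8-dimethyl-2H-chromen-2-yl]methyl}-3a,7a-dimethyl-5-[2-methyl-2-(triethylsilyloxy)propyl]-1,2,3,3a,7,7a-hexahydro-4H-inden-4-one | COc1cc(C)c2c(c1)C=C[C@@](C)(CC1=C(CC(C)(C)O[Si](CC)(CC)CC)C(=O)[C@@]3(C)CCC[C@]3(C)C1)O2 | intermediate
29 | (3aS,7aR)-5-(2-hydroxy-2-methylpropyl)-6-{[(2R)-6-methoxy-2,8-dimethyl-2H-chromen-2-yl]methyl}-3a,7a-dimethyl-1,2,3,3a,7,7a-hexahydro-4H-inden-4-one | COc1cc(C)c2c(c1)C=C[C@@](C)(CC1=C(CC(C)(C)O)C(=O)[C@@]3(C)CCC[C@]3(C)C1)O2 | target

## Step count and least certain steps

Total: 16 steps. Longest linear sequence: 12 steps (from 4 through steps 3–10 and 13–16; the branch from 1 through steps 1, 2, 5–10 and 13–16 is equally long; the chromone branch from 18 joins at step 13).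

**Step 13 (proposed new method).** Facial discrimination at C2 may be poor, because the 2-methyl group makes the two faces of the cation alike and slows the catalyst-bound pathway relative to addition to the free ion pair. The cation may also lose a proton from its 2-methyl group instead of being attacked. The fallback gives up catalyst control and uses known chemistry. It sets out from 17 and 23 and runs the vinylogous Mukaiyama addition with TBSOTf alone, a reaction known for 2-substituted 4-silyloxybenzopyrylium salts and silyloxy dienes. This should give 25 together with the C2-epimeric silyl enol ether F1; the same acid hydrolysis gives 26 and the (2S)-chromanone F2. Because the bicycle is enantiopure these are diastereomers and are separated by chromatography. F2 is recycled with DBU in warm toluene: retro-oxa-Michael opening to the 2-hydroxyaryl enone F3 and re-closure regenerates the 26/F2 mixture. The route is rejoined at 26.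

**Step 9 (key step).** The Michael addition joins a tetrasubstituted enol to a β,β-disubstituted acceptor, so it may be slow. Enantiomeric purity may be lost through E/Z scrambling of the enone by way of the dienamine, or through retro-Michael reaction before ring C closes. Closure through the minor cis adduct is a further channel. The fallback separates ring construction from the question of absolute configuration. It sets out from 14 and runs the cascade with an achiral base (KOt-Bu, t-BuOH–THF, 0 °C → rt), which should give the racemic Michael adduct (15 with its enantiomer F4) and then the racemic trans-enone (16 with its enantiomer F5). 16 is separated from F5 by preparative chromatography on a chiral stationary phase (cellulose tris(3,5-dimethylphenylcarbamate)). The route is rejoined at 16.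

**Step 10.** Deprotonation may take place at C7 instead of the C6 methyl group, since a ring-conjugated dienolate is usually the more stable one. The fallback replaces regioselective deprotonation by regioconvergent use of a mixture. It sets out from 16 and uses soft enolisation (TBSOTf, Et3N, CH2Cl2), which should give 17 together with the ring-conjugated dienol ether F6, the two interconverting through the O-silylated enone cation. The mixture is taken into step 13, where F6 could bond only through its neopentylic ring carbon and should not compete; unreacted F6 returns 16 on the acidic work-up for another pass. The route is rejoined at 17.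

**Step 7.** Transfer from the mixed alanate may be unselective (methyl or butyl instead of alkenyl), and acetaldehyde may be enolised by the basic ate complex, so conversion to 13 may be low. The fallback isolates the alkenyl unit first. It sets out from 10: the same carboalumination is quenched with I2 to give the vinyl iodide (10E)-11-iodo-2,6,10-trimethyl-2-(triethylsilyloxy)undec-10-en-5-ol F7, which can be purified. A Nozaki–Hiyama–Kishi addition to acetaldehyde (CrCl2, NiCl2 cat., DMF), which tolerates the free hydroxyl, then gives 13. The route is rejoined at 13.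

**Step 14.** Over-reduction of the ring C carbonyl or conjugate reduction may compete if the hindered enone is more reactive than expected. The fallback reduces both carbonyls deliberately and differentiates the carbinols by sterics. It sets out from 26: NaBH4 with CeCl3·7H2O in MeOH gives the diol F8. MsCl and Et3N mesylate only the less hindered benzylic carbinol (mesylate F9, not isolated), which eliminates to the chromene allylic alcohol F10. MnO2 (or Dess–Martin periodinane) then re-oxidises the hindered allylic alcohol. The route is rejoined at 28.

## Further compounds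

F1 | step 13 | C2 epimer of 25: (3aS,7aR)-6-{[(2S)-4-(tert-butyldimethylsilyloxy)-6-methoxy-2,8-dimethyl-2H-chromen-2-yl]methyl}-3a,7a-dimethyl-5-[2-methyl-2-(triethylsilyloxy)propyl]-1,2,3,3a,7,7a-hexahydro-4H-inden-4-one | COc1cc(C)c2c(c1)C(O[Si](C)(C)C(C)(C)C)=C[C@](C)(CC1=C(CC(C)(C)O[Si](CC)(CC)CC)C(=O)[C@@]3(C)CCC[C@]3(C)C1)O2
F2 | step 13 | C2 epimer of 26: (3aS,7aR)-6-{[(2S)-6-methoxy-2,8-dimethyl-4-oxo-3,4-dihydro-2H-chromen-2-yl]methyl}-3a,7a-dimethyl-5-[2-methyl-2-(triethylsilyloxy)propyl]-1,2,3,3a,7,7a-hexahydro-4H-inden-4-one | COc1cc(C)c2c(c1)C(=O)C[C@](C)(CC1=C(CC(C)(C)O[Si](CC)(CC)CC)C(=O)[C@@]3(C)CCC[C@]3(C)C1)O2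
F3 | step 13 | (3aS,7aR)-6-[4-(2-hydroxy-5-methoxy-3-methylphenyl)-2-methyl-4-oxobut-2-en-1-yl]-3a,7a-dimethyl-5-[2-methyl-2-(triethylsilyloxy)propyl]-1,2,3,3a,7,7a-hexahydro-4H-inden-4-one (E/Z mixture) | COc1cc(C)c(O)c(c1)C(=O)C=C(C)CC1=C(CC(C)(C)O[Si](CC)(CC)CC)C(=O)[C@@]2(C)CCC[C@]2(C)C1
F4 | step 9 | enantiomer of 15: 1-[(1R,2S)-1,2-dimethyl-2-(2-oxopropyl)cyclopentyl]-4-methyl-4-(triethylsilyloxy)pentan-1-one | O=C(CCC(C)(C)O[Si](CC)(CC)CC)[C@]1(C)CCC[C@@]1(C)CC(C)=O
F5 | step 9 | enantiomer of 16: (3aR,7aS)-3a,6,7a-trimethyl-5-[2-methyl-2-(triethylsilyloxy)propyl]-1,2,3,3a,7,7a-hexahydro-4H-inden-4-one | CC1=C(CC(C)(C)O[Si](CC)(CC)CC)C(=O)[C@]2(C)CCC[C@@]2(C)C1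
F6 | step 10 | (3aS,7aR)-4-(tert-butyldimethylsilyloxy)-3a,6,7a-trimethyl-5-[2-methyl-2-(triethylsilyloxy)propyl]-2,3,3a,7a-tetrahydro-1H-indene | CC1=C[C@@]2(C)CCC[C@]2(C)C(O[Si](C)(C)C(C)(C)C)=C1CC(C)(C)O[Si](CC)(CC)CC
F7 | step 7 | (10E)-11-iodo-2,6,10-trimethyl-2-(triethylsilyloxy)undec-10-en-5-ol | I/C=C(\C)CCCC(C)C(O)CCC(C)(C)O[Si](CC)(CC)CC
F8 | step 14 | (3aS,7aR)-6-{[(2R)-4-hydroxy-6-methoxy-2,8-dimethyl-3,4-dihydro-2H-chromen-2-yl]methyl}-3a,7a-dimethyl-5-[2-methyl-2-(triethylsilyloxy)propyl]-2,3,3a,4,7,7a-hexahydro-1H-inden-4-ol (carbinol epimers) | COc1cc(C)c2c(c1)C(O)C[C@@](C)(CC1=C(CC(C)(C)O[Si](CC)(CC)CC)C(O)[C@@]3(C)CCC[C@]3(C)C1)O2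
F9 | step 14 | 4-O-methanesulfonate of F8 at the chromanol carbinol | COc1cc(C)c2c(c1)C(OS(C)(=O)=O)C[C@@](C)(CC1=C(CC(C)(C)O[Si](CC)(CC)CC)C(O)[C@@]3(C)CCC[C@]3(C)C1)O2
F10 | step 14 | (3aS,7aR)-6-{[(2R)-6-methoxy-2,8-dimethyl-2H-chromen-2-yl]methyl}-3a,7a-dimethyl-5-[2-methyl-2-(triethylsilyloxy)propyl]-2,3,3a,4,7,7a-hexahydro-1H-inden-4-ol (carbinol epimers) | COc1cc(C)c2c(c1)C=C[C@@](C)(CC1=C(CC(C)(C)O[Si](CC)(CC)CC)C(O)[C@@]3(C)CCC[C@]3(C)C1)O2
A1 | alternative 1 | tert-butyl{[(2S)-6-methoxy-2,8-dimethyl-2H-chromen-2-yl]methoxy}dimethylsilane | COc1cc(C)c2c(c1)C=C[C@@](C)(CO[Si](C)(C)C(C)(C)C)O2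
A2 | alternative 1 | tert-butyl{[(2S,3Z)-2-methyl-2-(prop-1-yn-1-yloxy)hex-3-en-5-yn-1-yl]oxy}dimethylsilane | CC#CO[C@](C)(CO[Si](C)(C)C(C)(C)C)/C=C\C#C
A3 | alternative 1 | methoxyethyne | COC#C
A4 | alternative 2 | bis[(1R,2S,5R)-2-isopropyl-5-methylcyclohexyl] (1S,2S)-1,2-dimethylcyclopentane-1,2-dicarboxylate | C[C@@H]1CC[C@H]([C@@H](C1)OC(=O)[C@@]3(C)CCC[C@]3(C)C(=O)O[C@@H]2C[C@H](C)CC[C@H]2C(C)C)C(C)C
A5 | alternative 2 | bis[(1R,2S,5R)-2-isopropyl-5-methylcyclohexyl] 2,3-dimethylbutanedioate | CC(C(C)C(=O)O[C@@H]1C[C@H](C)CC[C@H]1C(C)C)C(=O)O[C@@H]1C[C@H](C)CC[C@H]1C(C)C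
A6 | alternative 2 | 1,3-dibromopropane | BrCCCBr
A7 | alternative 3 | (3aS,7aR)-6-{[(2R,3S)-3-hydroxy-6-methoxy-2,8-dimethyl-3,4-dihydro-2H-chromen-2-yl]methyl}-5-(2-hydroxy-2-methylpropyl)-3a,7a-dimethyl-1,2,3,3a,7,7a-hexahydro-4H-inden-4-one | COc1cc(C)c2c(c1)C[C@H](O)[C@@](C)(CC3=C(CC(C)(C)O)C(=O)[C@@]4(C)CCC[C@]4(C)C3)O2
A8 | alternative 3 | (3aS,7aR)-6-{[(2S,3S)-3-(2-hydroxy-5-methoxy-3-methylbenzyl)-2-methyloxiran-2-yl]methyl}-5-(2-hydroxy-2-methylpropyl)-3a,7a-dimethyl-1,2,3,3a,7,7a-hexahydro-4H-inden-4-one | COc1cc(C)c(O)c(c1)C[C@@H]2O[C@@]2(C)CC3=C(CC(C)(C)O)C(=O)[C@@]4(C)CCC[C@]4(C)C3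
A9 | alternative 3 | (3aS,7aR)-6-[(2E)-4-(2-hydroxy-5-methoxy-3-methylphenyl)-2-methylbut-2-en-1-yl]-5-(2-hydroxy-2-methylpropyl)-3a,7a-dimethyl-1,2,3,3a,7,7a-hexahydro-4H-inden-4-one | COc1cc(C)c(O)c(c1)C/C=C(\C)CC3=C(CC(C)(C)O)C(=O)[C@@]4(C)CCC[C@]4(C)C3
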